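**Retrosynthetic overview**

- The strategy rests on the 4-pyranone ring C: carbonyl carbon C4 sits between ring-A carbon C4a and the C3=C2 unit that bears ring B, and O1 is bound to ring-A carbon C8a. Ring C is therefore cut into carbon monoxide (C4), an arylacetylene (C3–C2 plus ring B) and an ortho-iodophenol (C4a–I, C8a–OH).
- The ring-A fragment comes from one iodination of symmetric 3,4,5-trimethoxyphenol. The ring-B alkyne comes from 2,3,4-trimethoxybenzaldehyde by ortho demethylation, benzylation, Baeyer–Villiger oxidation, ortho iodination, methylation, Sonogashira coupling and desilylation.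
- A single BCl3 operation at the end frees O3' (benzyl ether) and O5 (peri methyl ether).
- Rings A and B are bought as benzenes; ring C is the only ring formed, last, in step 9. The target has no stereocentre.

Key step: step 9

Assumption: the C=C geometry of the transient enaminone 15 is left undefined, because either isomer gives the same pyranone; locants C2–C8a and C1'–C6' follow flavone numbering.

**Route**

Step 1
Reactants: 1 3,4,5-trimethoxyphenol
Product: 2 2-iodo-3,4,5-trimethoxyphenol
Conditions: NIS (1.0 equiv), CH2Cl2, −20 → 0 °C, dark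
Reagents that add atoms: N-iodosuccinimide, O=C1CCC(=O)N1I
Why: Electrophilic aromatic iodination in which the hydroxyl is the strongest activator and its two ortho positions are equivalent by symmetry, so one equivalent of NIS at low temperature should give a single mono-iodide.

Step 2
Reactants: 3 2,3,4-trimethoxybenzaldehyde
Product: 4 2-hydroxy-3,4-dimethoxybenzaldehyde
Conditions: BCl3 (1.1 equiv), CH2Cl2, 0 °C → rt; then H2O
Reagents that add atoms: none
Why: Chelation-controlled Lewis-acid ether cleavage, in which BCl3 is held between the aldehyde oxygen and the C2 methoxy oxygen in a six-membered chelate so that chloride should remove only that methyl group.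

Step 3
Reactants: 4 2-hydroxy-3,4-dimethoxybenzaldehyde
Product: 5 2-(benzyloxy)-3,4-dimethoxybenzaldehyde
Conditions: BnBr, K2CO3, DMF, 60 °C
Reagents that add atoms: benzyl bromide, BrCc1ccccc1
Why: Williamson ether synthesis on the only phenol present, with gentle heating to overcome its hydrogen bond to the aldehyde.

Step 4
Reactants: 5 2-(benzyloxy)-3,4-dimethoxybenzaldehyde
Product: 7 2-(benzyloxy)-3,4-dimethoxyphenol, via aryl formate 6 (not isolated)
Conditions: mCPBA, CH2Cl2, 0 °C → rt; aq. NaHCO3/Na2S2O3 wash; then K2CO3 (cat.), MeOH, rt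
Reagents that add atoms: meta-chloroperoxybenzoic acid, O=C(OO)c1cccc(Cl)c1
Why: Baeyer–Villiger (Dakin-type) oxidation in which the aryl group, made electron-rich by its ortho and para alkoxy groups, migrates in preference to hydride to give formate 6, which base-catalysed methanolysis should convert to the phenol.

Step 5
Reactants: 7 2-(benzyloxy)-3,4-dimethoxyphenol
Product: 8 2-(benzyloxy)-6-iodo-3,4-dimethoxyphenol
Conditions: NIS (1.05 equiv), MeCN, −10 °C → rt, dark
Reagents that add atoms: N-iodosuccinimide, O=C1CCC(=O)N1I
Why: Electrophilic aromatic iodination directed by the free hydroxyl, whose para position is blocked by the C4 methoxy group, so that attack should occur at the single open ortho carbon C6 (also para to the C3 methoxy group).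

Step 6
Reactants: 8 2-(benzyloxy)-6-iodo-3,4-dimethoxyphenol
Product: 9 3-(benzyloxy)-1-iodo-2,4,5-trimethoxybenzene
Conditions: MeI, K2CO3, DMF, rt
Reagents that add atoms: iodomethane, CI
Why: Williamson O-methylation of the phenoxide, which should be clean because no other acidic or nucleophilic site is present.

Step 7
Reactants: 9 3-(benzyloxy)-1-iodo-2,4,5-trimethoxybenzene; 10 trimethylsilylacetylene
Product: 11 {[3-(benzyloxy)-2,4,5-trimethoxyphenyl]ethynyl}trimethylsilane
Conditions: PdCl2(PPh3)2 (3 mol%), CuI (5 mol%), Et3N, THF, 50 °C, degassed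
Reagents that add atoms: none
Why: Sonogashira coupling, for which an aryl iodide is reactive enough to offset the electron-rich, mono-ortho-substituted ring, and which leaves the ethers untouched.

Step 8
Reactants: 11 {[3-(benzyloxy)-2,4,5-trimethoxyphenyl]ethynyl}trimethylsilane
Product: 12 3-(benzyloxy)-1-ethynyl-2,4,5-trimethoxybenzene
Conditions: K2CO3 (cat.), MeOH/THF, rt
Reagents that add atoms: none
Why: Methoxide-catalysed protodesilylation of the alkynylsilane, which should free the terminal alkyne without affecting the benzyl or methyl ethers.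

Step 9
Reactants: 2 2-iodo-3,4,5-trimethoxyphenol; 12 3-(benzyloxy)-1-ethynyl-2,4,5-trimethoxybenzene; 13 carbon monoxide
Product: 16 2-[3-(benzyloxy)-2,4,5-trimethoxyphenyl]-5,6,7-trimethoxy-4H-chromen-4-one (3'-O-benzyl-5-O-methylpsiadiarabicin), via ortho-hydroxyaryl ynone 14 (not isolated), via diethylamino enone 15 (not isolated)
Conditions: PdCl2(dppf) (5 mol%), CO (20 atm), Et2NH, 120 °C, autoclave, copper-free
Reagents that add atoms: none
Why: Zerovalent palladium generated from PdCl2(dppf) inserts into the C–I bond of 2, migratory insertion of CO gives the aroylpalladium species, and amine-assisted transfer of the acetylide of 12 with reductive elimination forms C4a–C4 and C4–C3 on the CO carbon and releases ynone 14. Diethylamine adds in conjugate fashion to 14 to give enaminone 15, and the ortho hydroxyl then attacks the amine-bearing carbon and expels diethylamine (addition–elimination), forming O1–C2. The closest known reaction type is the palladium-catalysed carbonylative annulation of ortho-iodophenols with terminal arylacetylenes to flavones (carbonylative Sonogashira coupling followed by amine-promoted cyclization). Ring C, the only ring formed, closes in a net 6-endo mode onto the former internal alkyne carbon; no stereocentre arises. The step needs CO insertion ahead of alkynylation (otherwise a 2-arylbenzofuran would form) and 6-endo over 5-exo closure (otherwise an aurone would form). The first is secured by CO pressure, the absence of copper and the ready aryl-to-CO migration of the electron-rich trimethoxyaryl palladium species, the second by closure through enaminone 15, whose amine-bearing carbon is the only electrophilic position offered to the phenol oxygen.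

Step 10
Reactants: 16 2-[3-(benzyloxy)-2,4,5-trimethoxyphenyl]-5,6,7-trimethoxy-4H-chromen-4-one
Product: 17 psiadiarabicin, 5-hydroxy-2-(3-hydroxy-2,4,5-trimethoxyphenyl)-6,7-dimethoxy-4H-chromen-4-one
Conditions: BCl3 (4 equiv), pentamethylbenzene (3 equiv), CH2Cl2, −78 → 0 °C; then dilute aq. HCl
Reagents that add atoms: none
Why: Lewis-acid ether cleavage in which BCl3 ionises the benzyl ether at O3' (the benzyl cation being trapped by pentamethylbenzene) and, chelated between the C4 carbonyl and O5, removes the peri methyl group, while the five methoxy groups that lack such chelation should survive at or below 0 °C.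

**Compound list**

1 | 3,4,5-trimethoxyphenol | COc1cc(O)cc(OC)c1OC | starting material
2 | 2-iodo-3,4,5-trimethoxyphenol | COc1cc(O)c(I)c(OC)c1OC | intermediate
3 | 2,3,4-trimethoxybenzaldehyde | COc1ccc(C=O)c(OC)c1OC | starting material
4 | 2-hydroxy-3,4-dimethoxybenzaldehyde | COc1ccc(C=O)c(O)c1OC | intermediate
5 | 2-(benzyloxy)-3,4-dimethoxybenzaldehyde | COc1ccc(C=O)c(OCc2ccccc2)c1OC | intermediate
6 | 2-(benzyloxy)-3,4-dimethoxyphenyl formate | COc1ccc(OC=O)c(OCc2ccccc2)c1OC | intermediate
7 | 2-(benzyloxy)-3,4-dimethoxyphenol | COc1ccc(O)c(OCc2ccccc2)c1OC | intermediate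
8 | 2-(benzyloxy)-6-iodo-3,4-dimethoxyphenol | COc1cc(I)c(O)c(OCc2ccccc2)c1OC | intermediate
9 | 3-(benzyloxy)-1-iodo-2,4,5-trimethoxybenzene | COc1cc(I)c(OC)c(OCc2ccccc2)c1OC | intermediate
10 | trimethylsilylacetylene | C#C[Si](C)(C)C | starting material
11 | {[3-(benzyloxy)-2,4,5-trimethoxyphenyl]ethynyl}trimethylsilane | COc1cc(C#C[Si](C)(C)C)c(OC)c(OCc2ccccc2)c1OC | intermediate
12 | 3-(benzyloxy)-1-ethynyl-2,4,5-trimethoxybenzene | C#Cc1cc(OC)c(OC)c(OCc2ccccc2)c1OC | intermediate
13 | carbon monoxide | [C-]#[O+] | starting material
14 | 3-[3-(benzyloxy)-2,4,5-trimethoxyphenyl]-1-(2-hydroxy-4,5,6-trimethoxyphenyl)prop-2-yn-1-one | COc1cc(O)c(C(=O)C#Cc2cc(OC)c(OC)c(OCc3ccccc3)c2OC)c(OC)c1OC | intermediate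
15 | 3-[3-(benzyloxy)-2,4,5-trimethoxyphenyl]-3-(diethylamino)-1-(2-hydroxy-4,5,6-trimethoxyphenyl)prop-2-en-1-one (C=C geometry undefined) | COc1cc(O)c(C(=O)C=C(N(CC)CC)c2cc(OC)c(OC)c(OCc3ccccc3)c2OC)c(OC)c1OC | intermediate
16 | 2-[3-(benzyloxy)-2,4,5-trimethoxyphenyl]-5,6,7-trimethoxy-4H-chromen-4-one | COc1cc(-c2cc(=O)c3c(OC)c(OC)c(OC)cc3o2)c(OC)c(OCc2ccccc2)c1OC | intermediate
17 | psiadiarabicin | COc1cc(-c2cc(=O)c3c(O)c(OC)c(OC)cc3o2)c(OC)c(O)c1OC | target

**Step count**

Total steps: 10. Longest linear sequence: 9 steps (from 3 through steps 2–10).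

**Steps most likely to fail**

Step 9. Oxidative addition at the electron-rich C–I bond flanked by hydroxyl and methoxyl may be slow. Aminocarbonylation by diethylamine or alkynylation without CO uptake may then compete. If only the ring closure lags, ynone 14 can be isolated and heated with Et2NH in EtOH. The fallback that changes the approach brings in the carbonyl carbon as a formyl group instead of CO; it sets out from 1 and 12 and comes back at 14.
- Phenol 1 is ortho-formylated (MgCl2, Et3N, paraformaldehyde, MeCN, reflux) to 2-hydroxy-4,5,6-trimethoxybenzaldehyde F1.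
- Alkyne 12 is deprotonated (n-BuLi, THF, −78 °C) to lithium [3-(benzyloxy)-2,4,5-trimethoxyphenyl]acetylide F2.
- Addition of 2.2 equivalents of F2 to F1 (the first equivalent is consumed by the phenol and returns 12 on work-up) should give racemic 2-{3-[3-(benzyloxy)-2,4,5-trimethoxyphenyl]-1-hydroxyprop-2-yn-1-yl}-3,4,5-trimethoxyphenol F3.
- MnO2 in CH2Cl2 should oxidise F3 to ynone 14, which Et2NH in EtOH at reflux closes through 15 to flavone 16.

Step 10. Lewis-acid cleavage may run on to the methoxy groups next to the newly freed hydroxyls (O6, O2', O4'), or the benzyl cation may be transferred to the nucleophilic ring-A carbon C8. The fallback separates the two deprotections by mechanism; it sets out from 16 and comes back at 17.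
- Hydrogenolysis of 16 (H2, Pd/C, EtOAc/MeOH, rt) should give 3'-hydroxy-5,6,7,2',4',5'-hexamethoxyflavone F4.
- Chelation-controlled peri demethylation of F4 (AlCl3, MeCN, 50 °C; then dilute aq. HCl) should give psiadiarabicin 17.

Step 5. Iodination may go ortho to the C4 methoxyl instead of ortho to the hydroxyl, a second iodine may be introduced, or the electron-rich phenol may be oxidised towards a quinone. The fallback fixes the ortho position through a magnesium phenoxide and dispenses with the aryl iodide; it sets out from 7 and comes back at 12, bypassing 8, 9 and 11.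
- Ortho-formylation of 7 (MgCl2, Et3N, paraformaldehyde, MeCN, reflux) should give 3-(benzyloxy)-2-hydroxy-4,5-dimethoxybenzaldehyde F5.
- O-Methylation (MeI, K2CO3, DMF, 50 °C) should give 3-(benzyloxy)-2,4,5-trimethoxybenzaldehyde F6.
- Ohira–Bestmann homologation of F6 (dimethyl (1-diazo-2-oxopropyl)phosphonate, K2CO3, MeOH, rt) should give alkyne 12.

**Further compounds**

F1 | step 9 | 2-hydroxy-4,5,6-trimethoxybenzaldehyde | COc1cc(O)c(C=O)c(OC)c1OC
F2 | step 9 | lithium [3-(benzyloxy)-2,4,5-trimethoxyphenyl]acetylide | [Li]C#Cc1cc(OC)c(OC)c(OCc2ccccc2)c1OC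
F3 | step 9 | racemic 2-{3-[3-(benzyloxy)-2,4,5-trimethoxyphenyl]-1-hydroxyprop-2-yn-1-yl}-3,4,5-trimethoxyphenol | COc1cc(O)c(C(O)C#Cc2cc(OC)c(OC)c(OCc3ccccc3)c2OC)c(OC)c1OC
F4 | step 10 | 3'-hydroxy-5,6,7,2',4',5'-hexamethoxyflavone | COc1cc(-c2cc(=O)c3c(OC)c(OC)c(OC)cc3o2)c(OC)c(O)c1OC
F5 | step 5 | 3-(benzyloxy)-2-hydroxy-4,5-dimethoxybenzaldehyde | COc1cc(C=O)c(O)c(OCc2ccccc2)c1OC
F6 | step 5 | 3-(benzyloxy)-2,4,5-trimethoxybenzaldehyde | COc1cc(C=O)c(OC)c(OCc2ccccc2)c1OC
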